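The side chain (numbered from the OCH2 carbon, C1') is cut from isofraxidin at the aryl O–C1' bond and traced back to an E-trisubstituted allylic alcohol, itself opened at C3'–CH3 and C1'–C2'. The feature exploited is that on the oxirane ring (O, C2', C3') the C3' methyl group sits cis to the C1' carbon on C2': the pattern left by syn methyl–metal addition across a terminal alkyne followed by one-carbon capture at the metalated carbon. One operation thus makes both skeletal bonds and fixes the olefin geometry that epoxidation later turns into the two stereocentres. Its precursor is a skipped diynol: a terminal alkyne one CH2 away from an internal alkyne bearing the tertiary carbinol.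

Key step: step 2

Remark: by CIP analysis the oxirane of the target is (2'R,3'R), the enantiomer expected from an (E)-3-methylalk-2-en-1-ol with D-(−)-diethyl tartrate; isofraxidin is taken as a purchased material.

Step 1
Reactants: 1 propargyl bromide; 2 2-methylbut-3-yn-2-ol
Product: 3 2-methylhepta-3,6-diyn-2-ol
Conditions: CuI, NaI, K2CO3, DMF, rt (2 in threefold excess)
Reagents that add atoms: none
Why: Copper-mediated sp–sp3 cross-coupling of a terminal alkyne with a propargylic bromide under carbonate base (iodide accelerates the substitution) is the standard entry to skipped diynes and tolerates the free tertiary hydroxyl, while the excess of cheap, volatile 2 suppresses a second propargylation at the new terminal alkyne of 3.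

Step 2
Reactants: 3 2-methylhepta-3,6-diyn-2-ol; 4 trimethylaluminium; 5 formaldehyde (as paraformaldehyde)
Product: 9 (E)-3,7-dimethyloct-2-en-5-yne-1,7-diol, via aluminium alkoxide 6 (not isolated), via alkenylalane 7 (not isolated), via lithium alkenylaluminate 8 (not isolated)
Conditions: Me3Al (3 equiv), Cp2ZrCl2 (0.25 equiv), CH2Cl2, 0 °C to rt; volatiles removed in vacuo; n-BuLi (2 equiv), hexane, −78 to 0 °C; (CH2O)n, THF, rt; then 1 M HCl, 0 °C
Reagents that add atoms: none
Why: Me3Al first turns the tertiary hydroxyl of 3 into alkoxide 6 with loss of methane, and the Me–Zr species generated from Cp2ZrCl2 and Me3Al then adds methyl and metal across the terminal triple bond in a concerted four-centre syn addition, methyl to the substituted carbon and (after Zr-to-Al exchange) aluminium to the CH terminus, to give alkenylalane 7. n-BuLi converts 7 into the more nucleophilic aluminate 8, whose alkenyl–Al bond adds to formaldehyde with retention, so the new CH2OH carbon ends cis to the new methyl group and trans to the propargylic CH2 (E-olefin of 9). The closest known reaction type is the Negishi zirconium-catalysed methylalumination of terminal alkynes with paraformaldehyde capture of the derived alanate, the standard entry to (E)-3-methylalk-2-en-1-ols, here applied to a skipped diynol. No ring is closed and no stereocentre is created: the two new skeletal bonds are C3–CH3 and C1–C2 of 9, and the olefin geometry is controlled by syn addition followed by stereoretentive exchange of C–Al for C–C. The step needs regioselectivity (methyl to the inner alkyne carbon) and site selectivity (terminal over internal alkyne), and both are secured by the bulk of the bimetallic reagent, which places the metal on the unhindered CH terminus and reacts far more slowly at the internal alkyne shielded by the quaternary C(CH3)2–OAlMe2 centre. The free hydroxyl needs no protecting group because it is masked in the flask as 6, for which one extra equivalent of Me3Al is supplied.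

Step 3
Reactants: 9 (E)-3,7-dimethyloct-2-en-5-yne-1,7-diol
Product: 11 (2E,5E)-3,7-dimethylocta-2,5-diene-1,7-diol, via sodium alkenylaluminate 10 (not isolated)
Conditions: NaAlH2(OCH2CH2OCH3)2 (3.5 equiv), THF, 0 °C to 40 °C; then H2O, aq. NaOH
Reagents that add atoms: none
Why: Hydroxyl-directed trans-reduction of a propargylic alcohol: after both hydroxyls have become alkoxyaluminates (H2 is lost), the tertiary propargylic oxygen delivers hydride to the nearer alkyne carbon and aluminium to the farther one in an anti hydroalumination that gives the five-membered alkenylaluminate 10, and protonolysis on work-up leaves the E-C5=C6 olefin, whereas the isolated trisubstituted olefin next to the primary alkoxide is not reduced.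

Step 4
Reactants: 11 (2E,5E)-3,7-dimethylocta-2,5-diene-1,7-diol
Product: 12 [(2R,3R)-3-[(2E)-4-hydroxy-4-methylpent-2-en-1-yl]-3-methyloxiran-2-yl]methanol
Conditions: Ti(OiPr)4 (0.1 equiv), D-(−)-diethyl tartrate (0.12 equiv), t-BuOOH (2 equiv), 4 Å molecular sieves, CH2Cl2, −20 °C
Reagents that add atoms: tert-butyl hydroperoxide, CC(C)(C)OO
Why: Sharpless asymmetric epoxidation: the primary allylic hydroxyl of 11 binds to the catalyst formed from Ti(OiPr)4 and the tartrate, and with the D-(−)-ester the peroxide oxygen is delivered to the face of the E-trisubstituted C2=C3 olefin that gives the (2R,3R)-oxirane (the mirror image of the (2S,3S) outcome established for geraniol-type alcohols with the L-(+)-ester), the cis relationship of the C3 methyl group and the CH2OH carbon being inherited from the E-olefin, while the tertiary allylic alcohol at C7 is epoxidised far more slowly so that C5=C6 stays intact.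

Step 5
Reactants: 12 [(2R,3R)-3-[(2E)-4-hydroxy-4-methylpent-2-en-1-yl]-3-methyloxiran-2-yl]methanol; 13 isofraxidin
Product: 14 7-{[(2R,3R)-3-[(2E)-4-hydroxy-4-methylpent-2-en-1-yl]-3-methyloxiran-2-yl]methoxy}-6,8-dimethoxy-2H-chromen-2-one
Conditions: PPh3, DIAD, THF, 0 °C to rt
Reagents that add atoms: none
Why: Mitsunobu etherification: PPh3 and DIAD activate only the primary hydroxyl of 12 (the tertiary one is inert), and the acidic phenol 13 displaces it by SN2 at the CH2 carbon, which is not a stereocentre, so both oxirane centres are carried through unchanged and the neutral conditions spare the oxirane and the lactone, as known for glycidol-type alcohols and phenols.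

Compound list
1 | propargyl bromide (3-bromoprop-1-yne) | BrCC#C | starting material
2 | 2-methylbut-3-yn-2-ol | CC(C)(O)C#C | starting material
3 | 2-methylhepta-3,6-diyn-2-ol | CC(C)(O)C#CCC#C | intermediate
4 | trimethylaluminium | C[Al](C)C | starting material
5 | formaldehyde (used as paraformaldehyde) | C=O | starting material
6 | dimethylaluminium 2-methylhepta-3,6-diyn-2-olate (not isolated) | C[Al](C)OC(C)(C)C#CCC#C | intermediate
7 | (E)-alkenyl(dimethyl)alane from syn methylalumination of 6, tertiary oxygen as O–AlMe2 (not isolated) | C[Al](C)/C=C(\C)CC#CC(C)(C)O[Al](C)C | intermediate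
8 | dilithium butyl(dimethyl)aluminate of 7, one n-butyl on each aluminium (not isolated) | [Li+].[Li+].CCCC[Al-](C)(C)/C=C(\C)CC#CC(C)(C)O[Al-](C)(C)CCCC | intermediate
9 | (E)-3,7-dimethyloct-2-en-5-yne-1,7-diol | OC/C=C(\C)CC#CC(C)(C)O | intermediate
10 | disodium salt of the five-membered cyclic alkenylaluminate (O–C7–C6=C5–Al) with the primary oxygen as alkoxyhydridoaluminate (not isolated) | [Na+].[Na+].COCCO[Al-]1(OCCOC)OC(C)(C)C=C1C/C(C)=C/CO[AlH-](OCCOC)OCCOC | intermediate
11 | (2E,5E)-3,7-dimethylocta-2,5-diene-1,7-diol | OC/C=C(\C)C/C=C/C(C)(C)O | intermediate
12 | [(2R,3R)-3-[(2E)-4-hydroxy-4-methylpent-2-en-1-yl]-3-methyloxiran-2-yl]methanol | OC[C@H]1O[C@]1(C)C/C=C/C(C)(C)O | intermediate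
13 | isofraxidin (7-hydroxy-6,8-dimethoxy-2H-chromen-2-one) | COc1cc2ccc(=O)oc2c(OC)c1O | starting material
14 | 7-{[(2R,3R)-3-[(2E)-4-hydroxy-4-methylpent-2-en-1-yl]-3-methyloxiran-2-yl]methoxy}-6,8-dimethoxy-2H-chromen-2-one (CNP0325711.2) | COc1cc2ccc(=O)oc2c(OC)c1OC[C@H]1O[C@]1(C)C/C=C/C(C)(C)O | target

Total step count: 5
Longest linear sequence: 5 steps (1 and 2 to 3, then 9, 11, 12 and 14)

Steps most likely to fail

Step 2 (key step). What may go wrong: carbometalation that does not stop at the terminal alkyne, isomerisation of the skipped diyne to allenic material under the Lewis-acidic and then basic conditions, or incomplete capture of the aluminate by formaldehyde so that protonolysis gives the isopropenyl compound. Fallback: the E-trisubstituted olefin is taken from an existing C5 unit and the alkyne is attached by allylic coupling, so no carbometalation is needed. It sets out from 2 and comes back at 9. Prenyl acetate F1 is hydroxylated at its E-methyl group (SeO2 cat., t-BuOOH, CH2Cl2) to (E)-4-hydroxy-3-methylbut-2-en-1-yl acetate F2. An Appel reaction (CBr4, PPh3) converts it into (E)-4-bromo-3-methylbut-2-en-1-yl acetate F3. This primary allylic bromide alkylates 2 under the copper conditions of step 1 to give (E)-7-hydroxy-3,7-dimethyloct-2-en-5-yn-1-yl acetate F4, and methanolysis (K2CO3, MeOH) should give 9.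

Step 1. What may go wrong: a second propargylation at the terminal alkyne of the product, and base-induced isomerisation or oligomerisation of the terminal skipped diyne during reaction or isolation. Fallback: the alkyne terminus is capped during the coupling. It sets out from 2 and comes back at 3. Coupling of 2 with 3-bromo-1-(trimethylsilyl)prop-1-yne F5 (CuI, NaI, K2CO3, DMF) should give 2-methyl-7-(trimethylsilyl)hepta-3,6-diyn-2-ol F6, which cannot couple again. Buffered fluoride desilylation (n-Bu4NF, AcOH, THF, 0 °C) then releases 3.

Step 5. What may go wrong: slow attack of the doubly ortho-substituted phenol, so that the activated alcohol is consumed by side reactions (alkylation of the reduced azodicarboxylate, oxirane opening). Fallback: two-stage sulfonate alkylation in place of the redox condensation. It sets out from 12 and comes back at 14. Selective sulfonylation of the primary hydroxyl (TsCl, Et3N, DMAP cat., CH2Cl2, 0 °C) gives [(2R,3R)-3-[(2E)-4-hydroxy-4-methylpent-2-en-1-yl]-3-methyloxiran-2-yl]methyl 4-methylbenzenesulfonate F7. Direct SN2 alkylation of 13 at the CH2 carbon (K2CO3, DMF, rt to 50 °C) should then give 14 with both oxirane centres unchanged.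

Further compounds
F1 | step 2 | prenyl acetate (3-methylbut-2-en-1-yl acetate; purchased) | CC(C)=CCOC(C)=O
F2 | step 2 | (E)-4-hydroxy-3-methylbut-2-en-1-yl acetate | CC(=O)OC/C=C(\C)CO
F3 | step 2 | (E)-4-bromo-3-methylbut-2-en-1-yl acetate | CC(=O)OC/C=C(\C)CBr
F4 | step 2 | (E)-7-hydroxy-3,7-dimethyloct-2-en-5-yn-1-yl acetate | CC(=O)OC/C=C(\C)CC#CC(C)(C)O
F5 | step 1 | 3-bromo-1-(trimethylsilyl)prop-1-yne (purchased) | C[Si](C)(C)C#CCBr
F6 | step 1 | 2-methyl-7-(trimethylsilyl)hepta-3,6-diyn-2-ol | CC(C)(O)C#CCC#C[Si](C)(C)C
F7 | step 5 | [(2R,3R)-3-[(2E)-4-hydroxy-4-methylpent-2-en-1-yl]-3-methyloxiran-2-yl]methyl 4-methylbenzenesulfonate | Cc1ccc(cc1)S(=O)(=O)OC[C@H]1O[C@]1(C)C/C=C/C(C)(C)O
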